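The benzoquinone ring (C1–C6, furan on C2) is grown on the furan from an open chain and is never coupled on as an arene. Photolysis of a (3E)-1-diazo-4-methoxy-5-(furan-2-yl)hexa-3,5-dien-2-one triggers a Wolff 1,2-shift of the dienyl group, which forms C5–C6, and the dienylketene so formed closes by 6π-electrocyclisation, which forms C3–C4; tautomerisation gives a 4-methoxyphenol, oxidised to the quinone. The step exploits the para C1/C4 oxygen pair and the three unsubstituted CH positions (C3, C5, C6) of the quinone ring: C4=O with C5–H is a latent ketene, C1–O an enol ether. The E geometry comes from ring-opening of a dihydropyranone.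

Key step: step 8

Remark on numbering: the quinone ring is numbered C1 (C=O next to the furyl-bearing carbon), C2 (furyl), C3–H, C4 (C=O), C5–H, C6–H. In diazo ketone 13 the chain atoms C1 (CHN2), C2 (C=O), C3 (CH=), C4 (C–OMe), C5 (C–furyl), C6 (=CH2) become quinone C5, C4, C6, C1, C2, C3.
Remark on materials: furan-3-carbaldehyde, (+)-B-allyldiisopinocampheylborane solution and methyl (2E)-4-bromo-3-methoxybut-2-enoate are taken as commercial. "FurR" below means the 4-[(1R)-4-methyl-1-(3-methylbutanoyloxy)pent-3-en-1-yl]furan-2-yl group.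

Step 1
Reactants: 1 furan-3-carbaldehyde
Product: 3 (1R)-1-(furan-3-yl)but-3-en-1-ol, via borinate ester 2 (not isolated)
Conditions: (+)-Ipc2B(allyl) (1.2 equiv), Et2O, −78 °C; then NaOH, H2O2, 0 → 20 °C
Reagents that add atoms: (+)-B-allyldiisopinocampheylborane (the antipode from (−)-α-pinene), C=CCB(C1CC2CC(C1C)C2(C)C)C1CC2CC(C1C)C2(C)C
Why: Brown asymmetric allylboration through a closed chair transition state, in which this antipode (the one that turns benzaldehyde into (R)-1-phenylbut-3-en-1-ol) delivers allyl to the Re face of the aldehyde and so sets the (R) carbinol centre.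

Step 2
Reactants: 3 (1R)-1-(furan-3-yl)but-3-en-1-ol
Product: 4 (1R)-1-(furan-3-yl)-4-methylpent-3-en-1-ol
Conditions: second-generation Grubbs catalyst (3 mol %), 2-methyl-2-butene (large excess), CH2Cl2, 40 °C
Reagents that add atoms: 2-methyl-2-butene, CC=C(C)C
Why: Olefin cross-metathesis of a terminal alkene with excess 2-methyl-2-butene is a standard way to install the dimethylvinyl terminus and touches neither the carbinol centre nor the furan.

Step 3
Reactants: 4 (1R)-1-(furan-3-yl)-4-methylpent-3-en-1-ol
Product: 5 (1R)-1-(furan-3-yl)-4-methylpent-3-en-1-yl 3-methylbutanoate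
Conditions: 3-methylbutanoyl chloride (1.2 equiv), pyridine, DMAP (cat.), CH2Cl2, 0 °C
Reagents that add atoms: 3-methylbutanoyl chloride, CC(C)CC(=O)Cl
Why: DMAP-catalysed O-acylation proceeds with retention because the C–O bond of the stereocentre is not broken, and the pyridine buffer protects the acid-labile furylic ester.

Step 4
Reactants: 5 (1R)-1-(furan-3-yl)-4-methylpent-3-en-1-yl 3-methylbutanoate
Product: 6 (1R)-4-methyl-1-[5-(4,4,5,5-tetramethyl-1,3,2-dioxaborolan-2-yl)furan-3-yl]pent-3-en-1-yl 3-methylbutanoate
Conditions: [Ir(OMe)(cod)]2 (1.5 mol %), 4,4'-di-tert-butyl-2,2'-bipyridine (3 mol %), B2pin2 (1.0 equiv), hexane, 25 °C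
Reagents that add atoms: bis(pinacolato)diboron, CC1(C)OB(OC1(C)C)B1OC(C)(C)C(C)(C)O1
Why: Iridium-catalysed aromatic C–H borylation is sterically controlled and should go to the furan α-position remote from the branched substituent (C5), while the ester and the trisubstituted alkene are inert.

Step 5
Reactants: 6 the furan-5-boronate from step 4; 7 methyl (2E)-4-bromo-3-methoxybut-2-enoate
Product: 8 methyl (2E)-3-methoxy-4-(FurR)but-2-enoate
Conditions: Pd(PPh3)4 (5 mol %), CsF (3 equiv), THF, 60 °C
Reagents that add atoms: none
Why: Suzuki–Miyaura coupling of a heteroaryl boronate with an allylic bromide through a π-allyl palladium intermediate joins at the CH2 terminus so that the push–pull enoate keeps its E geometry, and anhydrous fluoride activation spares the isovalerate and avoids hydrolysis of 7.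

Step 6
Reactants: 8 methyl (2E)-3-methoxy-4-(FurR)but-2-enoate
Product: 11 (2E)-3-methoxy-4-(FurR)penta-2,4-dienoic acid, via hydroxymethyl ester 9 (not isolated), via dihydropyranone 10 (not isolated)
Conditions: LiN(SiMe3)2 (1.05 equiv), THF, −78 °C; CH2O (gas, from cracked paraformaldehyde), −78 → −20 °C; argon purge; LiN(SiMe3)2 (1.2 equiv), −78 → 0 °C; aq. NH4Cl, extraction at pH 4
Reagents that add atoms: formaldehyde, C=O
Why: The doubly activated CH2 (furylic and γ to the vinylogous ester) is deprotonated selectively, the lithium dienolate adds formaldehyde at the γ-carbon (vinylogous aldol), the alkoxide lactonises onto the cis ester, and the second charge of base opens the dihydropyranone by E1cB loss of the carboxylate (the known base cleavage of 4-methoxy-5,6-dihydropyran-2-ones to 3-methoxydienoic acids), which carries the cis ring relation of carbonyl and C5 into the 2E geometry and erases the transient stereocentre.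

Step 7
Reactants: 11 (2E)-3-methoxy-4-(FurR)penta-2,4-dienoic acid
Product: 13 (3E)-1-diazo-4-methoxy-5-(FurR)hexa-3,5-dien-2-one, via acid chloride 12 (not isolated)
Conditions: 1-chloro-N,N,2-trimethylprop-1-en-1-amine (1.2 equiv), CH2Cl2, 0 °C; then CH2N2 (3 equiv, Et2O), −10 → 0 °C, dark; used at once
Reagents that add atoms: diazomethane, C=[N+]=[N-]
Why: Arndt–Eistert-type acylation of diazomethane by an acid chloride made under neutral conditions with the chloroenamine, the second equivalent of diazomethane taking up HCl so that the enol ether, the vinylfuran and the furylic ester never meet acid.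

Step 8
Reactants: 13 (3E)-1-diazo-4-methoxy-5-(FurR)hexa-3,5-dien-2-one
Product: 16 4-methoxy-3-(FurR)phenol, via dienylketene 14 (not isolated), via cyclohexadienone 15 (not isolated)
Conditions: hν (365 nm LEDs), degassed toluene (0.005 M), 20 °C; then 60 °C, 1 h
Reagents that add atoms: none
Why: Direct irradiation of the s-cis diazo ketone expels N2 with concerted 1,2-shift of the only group that can migrate, the dienyl carbon C3 of 13, from the carbonyl carbon to the diazo carbon (photochemical Wolff rearrangement with alkenyl migration, as in the vinylketene-forming stage of the Danheiser benzannulation), which makes the future C5–C6 bond and ketene 14. In 14 the ketene carbon and the terminal CH2 sit on the same side of the central enol-ether double bond, so the six-membered ring closes by thermal disrotatory 6π-electrocyclisation, forming C3–C4 and dienone 15, the closest known reaction being the closure of dienylketenes to cyclohexa-2,4-dienones that ends that benzannulation. Enolisation of 15 is driven by aromatisation and gives phenol 16 with the hydroxyl para to the methoxy group. No stereocentre is created, since C6 of 15 is a CH2, and the (R) ester centre is remote and untouched. The step needs Wolff shift to win over carbene capture by the 5,6-alkene, which metal-free excitation of the diazocarbonyl chromophore favours, and ring closure to win over intermolecular ketene trapping, which high dilution and the absence of nucleophiles secure. The cis relation needed for closure is built into the substrate because the 3,4-double bond of 13 comes from the six-membered lactone 10.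

Step 9
Reactants: 16 4-methoxy-3-(FurR)phenol
Product: 18 (1R)-1-[5-(3,6-dioxocyclohexa-1,4-dien-1-yl)furan-3-yl]-4-methylpent-3-en-1-yl 3-methylbutanoate, via hemiketal 17 (not isolated)
Conditions: PhI(OAc)2 (1.1 equiv), MeCN/H2O (4:1), 0 °C
Reagents that add atoms: water, O
Why: Oxidative demethylation of a 4-methoxyphenol by hypervalent iodine, in which ligand exchange at the phenol oxygen and two-electron oxidation let water add at the methoxy-bearing para carbon to give hemiketal 17, which loses methanol to the quinone under conditions that should leave furan, trisubstituted alkene and ester intact.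

Compound list
1 | furan-3-carbaldehyde | O=Cc1ccoc1 | starting material
2 | (1R)-1-(furan-3-yl)but-3-en-1-yl bis(isopinocampheyl)borinate, isopinocampheyl groups from (−)-α-pinene (their configuration is given by name only), formed in the flask | C=CC[C@@H](OB(C1CC2CC(C1C)C2(C)C)C1CC2CC(C1C)C2(C)C)c1ccoc1 | intermediate
3 | (1R)-1-(furan-3-yl)but-3-en-1-ol | C=CC[C@@H](O)c1ccoc1 | intermediate
4 | (1R)-1-(furan-3-yl)-4-methylpent-3-en-1-ol | CC(C)=CC[C@@H](O)c1ccoc1 | intermediate
5 | (1R)-1-(furan-3-yl)-4-methylpent-3-en-1-yl 3-methylbutanoate | CC(C)=CC[C@@H](OC(=O)CC(C)C)c1ccoc1 | intermediate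
6 | (1R)-4-methyl-1-[5-(4,4,5,5-tetramethyl-1,3,2-dioxaborolan-2-yl)furan-3-yl]pent-3-en-1-yl 3-methylbutanoate | CC(C)=CC[C@@H](OC(=O)CC(C)C)c1coc(B2OC(C)(C)C(C)(C)O2)c1 | intermediate
7 | methyl (2E)-4-bromo-3-methoxybut-2-enoate | COC(=O)/C=C(OC)\CBr | starting material
8 | methyl (2E)-3-methoxy-4-{4-[(1R)-4-methyl-1-(3-methylbutanoyloxy)pent-3-en-1-yl]furan-2-yl}but-2-enoate | CC(C)=CC[C@@H](OC(=O)CC(C)C)c1coc(C/C(OC)=C\C(=O)OC)c1 | intermediate
9 | methyl (2E)-5-hydroxy-3-methoxy-4-{4-[(1R)-4-methyl-1-(3-methylbutanoyloxy)pent-3-en-1-yl]furan-2-yl}pent-2-enoate, as its lithium alkoxide, both C4 epimers, formed in the flask | CC(C)=CC[C@@H](OC(=O)CC(C)C)c1coc(C(CO)/C(OC)=C\C(=O)OC)c1 | intermediate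
10 | 4-methoxy-5-{4-[(1R)-4-methyl-1-(3-methylbutanoyloxy)pent-3-en-1-yl]furan-2-yl}-5,6-dihydro-2H-pyran-2-one, both C5 epimers, formed in the flask | CC(C)=CC[C@@H](OC(=O)CC(C)C)c1coc(C2COC(=O)C=C2OC)c1 | intermediate
11 | (2E)-3-methoxy-4-{4-[(1R)-4-methyl-1-(3-methylbutanoyloxy)pent-3-en-1-yl]furan-2-yl}penta-2,4-dienoic acid | CC(C)=CC[C@@H](OC(=O)CC(C)C)c1coc(C(=C)/C(OC)=C\C(=O)O)c1 | intermediate
12 | (2E)-3-methoxy-4-{4-[(1R)-4-methyl-1-(3-methylbutanoyloxy)pent-3-en-1-yl]furan-2-yl}penta-2,4-dienoyl chloride, formed in the flask | CC(C)=CC[C@@H](OC(=O)CC(C)C)c1coc(C(=C)/C(OC)=C\C(=O)Cl)c1 | intermediate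
13 | (3E)-1-diazo-4-methoxy-5-{4-[(1R)-4-methyl-1-(3-methylbutanoyloxy)pent-3-en-1-yl]furan-2-yl}hexa-3,5-dien-2-one | CC(C)=CC[C@@H](OC(=O)CC(C)C)c1coc(C(=C)/C(OC)=C\C(=O)C=[N+]=[N-])c1 | intermediate
14 | (3E)-4-methoxy-5-{4-[(1R)-4-methyl-1-(3-methylbutanoyloxy)pent-3-en-1-yl]furan-2-yl}hexa-1,3,5-trien-1-one (dienylketene), formed in the flask | CC(C)=CC[C@@H](OC(=O)CC(C)C)c1coc(C(=C)/C(OC)=C\C=C=O)c1 | intermediate
15 | 4-methoxy-5-{4-[(1R)-4-methyl-1-(3-methylbutanoyloxy)pent-3-en-1-yl]furan-2-yl}cyclohexa-2,4-dien-1-one, formed in the flask | CC(C)=CC[C@@H](OC(=O)CC(C)C)c1coc(C2=C(OC)C=CC(=O)C2)c1 | intermediate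
16 | (1R)-1-[5-(5-hydroxy-2-methoxyphenyl)furan-3-yl]-4-methylpent-3-en-1-yl 3-methylbutanoate (the 4-methoxy-3-furylphenol) | CC(C)=CC[C@@H](OC(=O)CC(C)C)c1coc(-c2cc(O)ccc2OC)c1 | intermediate
17 | (1R)-1-[5-(6-hydroxy-6-methoxy-3-oxocyclohexa-1,4-dien-1-yl)furan-3-yl]-4-methylpent-3-en-1-yl 3-methylbutanoate (hemiketal, both epimers at the ketal carbon), formed in the flask | CC(C)=CC[C@@H](OC(=O)CC(C)C)c1coc(C2=CC(=O)C=CC2(O)OC)c1 | intermediate
18 | (1R)-1-[5-(3,6-dioxocyclohexa-1,4-dien-1-yl)furan-3-yl]-4-methylpent-3-en-1-yl 3-methylbutanoate | CC(C)=CC[C@@H](OC(=O)CC(C)C)c1coc(C2=CC(=O)C=CC2=O)c1 | target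

Total step count: 9. Longest linear sequence: 9 steps (1 to 18); fragment 7 is bought.

Steps most likely to fail

Step 8. The excited diazo ketone or a free carbene may be diverted into intramolecular capture by the 5,6-alkene, the vinylfuran may photodegrade or polymerise, or the ketene may be trapped before it closes. Fallback: give up the ring construction and set out from boronate 6. Suzuki–Miyaura coupling of 6 with commercial 3-bromo-4-methoxyphenol (Pd(dppf)Cl2, K3PO4, dioxane/H2O, 60 °C) would give phenol 16 directly, where the route is rejoined. This fallback makes no new compound (F0).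

Step 6. Formaldehyde may attack the α-carbon of the lithium dienolate instead of the γ-carbon, the dienolate may lose the cis relation needed for lactonisation, and the lithium methoxide set free may cleave the isovalerate. Fallback from 8: convert it with LiN(SiMe3)2 and Me3SiCl (THF, −78 °C) into silyl ketene acetal F1. A Lewis-acid-catalysed vinylogous Mukaiyama aldol reaction of F1 with aqueous formaldehyde (Yb(OTf)3, 10 mol %, THF, 20 °C), which is γ-selective, would give hydroxy ester 9 without any methoxide present. KOtBu (2.1 equiv, THF, −40 → 0 °C) then takes 9 through lactone 10 to acid 11, where the route is rejoined.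

Step 7. Acylation of diazomethane by the deactivated vinylogous acid chloride may be slow, so that dipolar cycloaddition of diazomethane to the dienoyl system and HCl-induced decomposition take over. Fallback from 11: acid chloride 12 is made as before and treated with Me2CuLi (THF, −78 °C) to give methyl ketone F2. Detrifluoroacetylative diazo transfer follows: LiN(SiMe3)2, then CF3CO2CH2CF3 (THF, −78 °C) gives trifluoroacetyl diketone F3, and MsN3, Et3N, H2O in MeCN (20 °C) turns F3 into diazo ketone 13, where the route is rejoined. The methyl group is the only enolisable position of F2, so the diazo group can only enter at the required carbon.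

Further compounds
F0 | step 8 | none | none
F1 | step 6 | silyl ketene acetal of 8: (1R)-1-{5-[2,4-dimethoxy-4-(trimethylsilyloxy)buta-1,3-dien-1-yl]furan-3-yl}-4-methylpent-3-en-1-yl 3-methylbutanoate, mixture of double-bond isomers | CC(C)=CC[C@@H](OC(=O)CC(C)C)c1coc(C=C(OC)C=C(OC)O[Si](C)(C)C)c1
F2 | step 7 | methyl ketone: (3E)-4-methoxy-5-{4-[(1R)-4-methyl-1-(3-methylbutanoyloxy)pent-3-en-1-yl]furan-2-yl}hexa-3,5-dien-2-one | CC(C)=CC[C@@H](OC(=O)CC(C)C)c1coc(C(=C)/C(OC)=C\C(C)=O)c1
F3 | step 7 | trifluoroacetyl diketone: (5E)-1,1,1-trifluoro-6-methoxy-7-{4-[(1R)-4-methyl-1-(3-methylbutanoyloxy)pent-3-en-1-yl]furan-2-yl}octa-5,7-diene-2,4-dione | CC(C)=CC[C@@H](OC(=O)CC(C)C)c1coc(C(=C)/C(OC)=C\C(=O)CC(=O)C(F)(F)F)c1
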